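The cycloheptene is not closed as a seven-membered ring. In the five-membered ring C1–C5, quaternary C1 and ring-fusion C5 are the β- and α-carbons of the C4 oxygen function, so both belong to the C1=C5 bond of a cyclopentenone. Irradiation adds the tethered vinyl group C9=C10 across it, forming C1–C10 and a sacrificial C5–C9 bond. A cyclobutane and a cyclopentane close, and C1, C5 and C9 are set at once. The precursor is a 3-methylcyclopent-2-enone with a 4-silyloxy group (C2) and, on C5, a C6-silyloxy, C8-silyloxy pentenyl chain. SmI2 then cuts C5–C9, expels O8 and merges both small rings into the cycloheptene.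

Key step: step 10

**Numbering and faces.** C1 is the quaternary C(CH3), C2 is CH(OAc), C3 is CH2, C4 is C(OH)(i-Pr), and C5 is the ring-fusion CH. C6 is CH(O-anisoyl), C7 is CH2, C8 is C(CH3) and C9 is CH of the epoxide, and C10 is CH2. β is the face of the C1 methyl group. The target SMILES reads as 1β-CH3, 2α-OAc, 4β-OH/4α-i-Pr, 5α-H (trans fusion), 6α-O-anisoyl and 8α,9α-epoxide.

**Design points.**
- O2 carries TBS and O6 carries TES, so the two secondary oxygens can be unmasked one at a time.
- O8 is a TES ether rather than an ester. This avoids a β-acyloxy aldehyde, acyl transfer from O8 to the new O6 alkoxide, and nickel-allyl chemistry in the coupling. The silyloxy group can still leave from the C9 organosamarium.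
- C6 is set by a chiral chromium complex and C8 comes from the chiral pool, so every intermediate is a single stereoisomer.
- No base is used while C4 is a ketone, because O2 and O6 are both β to it. C5 is set by kinetic protonation.
- C2 is inverted by oxidation and hydroxyl-directed reduction, not by substitution at this neopentyl carbon.

**Assumption (chemistry).** Commercial (R)-linalool need not be optically pure, because C8 becomes sp2 in step 11 and any 8S material converges there.

Step 1
Reactants: 1 (S)-4-(tert-butyldimethylsilyloxy)cyclopent-2-en-1-one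
Product: 2 (3S,4S)-4-(tert-butyldimethylsilyloxy)-3-methyl-1-(trimethylsilyloxy)cyclopent-1-ene
Conditions: Me2CuLi (from MeLi, CuI), TMSCl, Et2O–THF, −78 °C
Reagents that add atoms: lithium dimethylcuprate [Li+].C[Cu-]C; chlorotrimethylsilane C[Si](C)(C)Cl
Why: TMSCl-accelerated organocuprate conjugate addition should deliver methyl anti to the silyloxy group and trap the enolate regiospecifically as its silyl enol ether; the new methine is flattened again in step 2 and the carbinol centre (future C2) is untouched.

Step 2
Reactants: 2 (3S,4S)-4-(tert-butyldimethylsilyloxy)-3-methyl-1-(trimethylsilyloxy)cyclopent-1-ene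
Product: 3 (S)-4-(tert-butyldimethylsilyloxy)-3-methylcyclopent-2-en-1-one
Conditions: Pd(OAc)2 (1.05 equiv), MeCN, rt
Reagents that add atoms: none
Why: Saegusa–Ito oxidation, in which the oxa-π-allylpalladium species can only lose the hydrogen on the methyl-bearing carbon, so the 3-methyl enone should form without disturbing the γ-silyloxy centre.

Step 3
Reactants: 3 (S)-4-(tert-butyldimethylsilyloxy)-3-methylcyclopent-2-en-1-one
Product: 4 (S)-4-(tert-butyldimethylsilyloxy)-2-iodo-3-methylcyclopent-2-en-1-one
Conditions: I2, pyridine–CH2Cl2, 0 °C → rt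
Reagents that add atoms: iodine II
Why: α-Iodination of an enone by the iodine/pyridine addition–elimination sequence (Baylis–Hillman-type activation) is established for 4-silyloxycyclopentenones and for 3-methylcyclopentenone and needs no strong base that could expel the γ-silyloxy group.

Step 4
Reactants: 5 (R)-(−)-linalool
Product: 6 (3R)-3,7-dimethyl-3-(triethylsilyloxy)octa-1,6-diene
Conditions: TESOTf, 2,6-lutidine, CH2Cl2, 0 °C
Reagents that add atoms: triethylsilyl triflate CC[Si](CC)(CC)OS(=O)(=O)C(F)(F)F
Why: Silyl triflate silylation copes with the hindered tertiary allylic alcohol, and the 8R centre comes from the chiral pool and is retained because no C–O bond is broken.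

Step 5
Reactants: 6 (3R)-3,7-dimethyl-3-(triethylsilyloxy)octa-1,6-diene
Product: 7 (4R)-4-methyl-4-(triethylsilyloxy)hex-5-enal
Conditions: O3 (1 equiv), pyridine, CH2Cl2, −78 °C
Reagents that add atoms: ozone [O-][O+]=O
Why: Chemoselective ozonolysis, in which the electron-rich trisubstituted alkene reacts much faster than the vinyl group next to the oxygenated quaternary carbon and pyridine turns the carbonyl oxide directly into the carbonyl compound, so no peroxide work-up is needed.

Step 6
Reactants: 7 (4R)-4-methyl-4-(triethylsilyloxy)hex-5-enal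
Product: 8 triisopropyl{[(1Z,4R)-4-methyl-4-(triethylsilyloxy)hexa-1,5-dien-1-yl]oxy}silane
Conditions: TIPSOTf, Et3N, CH2Cl2, 0 °C → rt
Reagents that add atoms: triisopropylsilyl triflate CC(C)[Si](C(C)C)(C(C)C)OS(=O)(=O)C(F)(F)F
Why: Soft enolisation of the aldehyde with a silyl triflate and a tertiary amine should give the mainly Z silyl enol ether, whose geometry is irrelevant because this double bond is cleaved next.

Step 7
Reactants: 8 triisopropyl{[(1Z,4R)-4-methyl-4-(triethylsilyloxy)hexa-1,5-dien-1-yl]oxy}silane
Product: 9 (3R)-3-methyl-3-(triethylsilyloxy)pent-4-enal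
Conditions: O3 (1 equiv), pyridine, CH2Cl2, −78 °C
Reagents that add atoms: ozone [O-][O+]=O
Why: Ozonolysis of the silyl enol ether, by far the most electron-rich alkene present, removes one carbon as the silyl formate (one-carbon degradation of an aldehyde) and gives a β-silyloxy aldehyde that is far less prone to β-elimination than a β-acyloxy aldehyde.

Step 8
Reactants: 4 (S)-4-(tert-butyldimethylsilyloxy)-2-iodo-3-methylcyclopent-2-en-1-one; 9 (3R)-3-methyl-3-(triethylsilyloxy)pent-4-enal
Product: 10 (4S)-4-(tert-butyldimethylsilyloxy)-2-[(1R,3R)-1-hydroxy-3-methyl-3-(triethylsilyloxy)pent-4-en-1-yl]-3-methylcyclopent-2-en-1-one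
Conditions: CrCl2 (4 equiv), NiCl2 (cat.), N-[2-(4-isopropyl-4,5-dihydrooxazol-2-yl)-6-methylphenyl]methanesulfonamide (antipode chosen for Si-face addition), Et3N, THF, rt
Reagents that add atoms: none
Why: Asymmetric Nozaki–Hiyama–Kishi reaction, in which zerovalent nickel inserts into the C–I bond, transmetallation gives an alkenyl species of trivalent chromium that tolerates the ketone and the silyl ethers, and the chiral sulfonamide ligand on chromium rather than the remote C2 and C8 centres directs addition to the Si face of the aldehyde and so sets 6R.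

Step 9
Reactants: 10 (4S)-4-(tert-butyldimethylsilyloxy)-2-[(1R,3R)-1-hydroxy-3-methyl-3-(triethylsilyloxy)pent-4-en-1-yl]-3-methylcyclopent-2-en-1-one
Product: 11 (4S)-4-(tert-butyldimethylsilyloxy)-3-methyl-2-[(1R,3R)-3-methyl-1,3-bis(triethylsilyloxy)pent-4-en-1-yl]cyclopent-2-en-1-one
Conditions: TESOTf, 2,6-lutidine, CH2Cl2, −78 °C
Reagents that add atoms: triethylsilyl triflate CC[Si](CC)(CC)OS(=O)(=O)C(F)(F)F
Why: Low-temperature triflate silylation caps the allylic alcohol without ionisation, and TES on O6 is chosen because it can later be removed beside TBS on O2.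

Step 10
Reactants: 11 (4S)-4-(tert-butyldimethylsilyloxy)-3-methyl-2-[(1R,3R)-3-methyl-1,3-bis(triethylsilyloxy)pent-4-en-1-yl]cyclopent-2-en-1-one
Product: 12 tricyclic photoadduct, 8-(tert-butyldimethylsilyloxy)-4,7-dimethyl-2,4-bis(triethylsilyloxy)tricyclo[5.3.0.0(1,5)]decan-10-one (route numbering: C4 ketone; C9 and C10 on the α face; 1β-CH3; 2β-OTBS; 6R-OTES; 8R-OTES; H9 on the side of C4)
Conditions: hν (medium-pressure Hg lamp, Pyrex, λ > 300 nm), degassed hexane, 0.005 M, 10 °C
Reagents that add atoms: none
Why: Light above 300 nm excites only the enone, whose triplet bonds from its α-carbon C5 to the inner vinyl carbon C9 and, after spin inversion of the resulting 1,4-biradical (tertiary C1, primary C10), from C1 to C10. This is the intramolecular enone–alkene [2+2] photocycloaddition known for 2-(pent-4-enyl)cyclopent-2-enones. The cyclopentane C5–C6–C7–C8–C9 closes first in the 5-exo mode preferred by a 1,6-diene with a three-atom tether (rule of five), and the cyclobutane C1–C5–C9–C10 closes second by biradical collapse, which gives the straight rather than the crossed adduct. C1 and C5 are fixed together by the enone face that is attacked, since the four-membered ring can only be cis-fused to the cyclopentanone: allylic 1,3-strain with the C1 methyl group holds H6 in the enone plane, which for the 6R centre places C7 below the α face, and the 2β-silyloxy group next to C1 screens the β face, so both controllers are matched. C9 is dictated by the cis fusion of the new bicyclo[3.2.0]heptane unit (H9 on the side of C4), and the 8R centre keeps the slim C–O bond rather than the methyl group on its concave side. The step therefore needs chemo-, regio- and α-facial selectivity, secured by the chromophore, the tether length and the C2/C6 pair, while dilution and degassing suppress dimerisation and triplet quenching.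

Step 11
Reactants: 12 tricyclic photoadduct
Product: 14 trans-fused C4 ketone (5α-H; 1β-CH3; 2β-OTBS; 6α-OTES; C8=C9), via samarium enolate 13 (not isolated)
Conditions: SmI2 (2.5 equiv), HMPA, t-BuOH, THF, −78 °C; aqueous work-up
Reagents that add atoms: none
Why: SmI2 ketyl fragmentation of a cyclobutyl ketone followed by reductive β-elimination, in which the C4 ketyl opens the strained C5–C9 bond (exocyclic to the cyclopentanone and aligned with the ketyl π orbital), the secondary C9 radical is reduced with the help of HMPA to an organosamarium that expels the β-silyloxy group on C8, and enolate 13 is protonated kinetically on its α face, anti to the axial C1 methyl and the 2β-silyloxy group, to give the trans-fused ketone.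

Step 12
Reactants: 14 trans-fused C4 ketone
Product: 16 4β,6α-diol (4α-isopropyl; 5α-H; 2β-OTBS; C8=C9), via tertiary carbinol TES ether 15 (not isolated)
Conditions: i-PrMgCl, LaCl3·2LiCl, THF, −20 → 0 °C; then 1 M aq HCl, THF, 0 °C
Reagents that add atoms: isopropylmagnesium chloride CC(C)[Mg]Cl
Why: Lanthanide-salt-promoted Grignard 1,2-addition (which suppresses enolisation, β-hydride reduction and loss of the β-silyloxy groups) should occur from the α face because the β face of C4 is flanked by the C1 methyl and the 2β-silyloxy group, giving 4β-OH/4α-i-Pr, and the dilute acid of the work-up then cleaves only the secondary TES ether.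

Step 13
Reactants: 16 4β,6α-diol
Product: 17 6α-(4-methoxybenzoate) (4β-OH; 2β-OTBS; C8=C9)
Conditions: 4-MeOC6H4COCl, DMAP, pyridine, CH2Cl2, rt → 40 °C
Reagents that add atoms: 4-methoxybenzoyl chloride COc1ccc(cc1)C(Cl)=O
Why: DMAP-catalysed acylation distinguishes the secondary 6α-hydroxyl from the tertiary 4β-hydroxyl, which does not acylate under these conditions, and C6 keeps its configuration because only the O–H bond reacts.

Step 14
Reactants: 17 6α-(4-methoxybenzoate)
Product: 18 2β-alcohol (6α-anisate; 4β-OH; C8=C9)
Conditions: HF·pyridine, pyridine–THF, 0 °C → rt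
Reagents that add atoms: none
Why: Fluoride desilylation under buffered, non-basic conditions removes the neopentyl TBS ether while sparing the aryl ester, the tertiary alcohol and the alkene and avoiding base-induced acyl migration.

Step 15
Reactants: 18 2β-alcohol
Product: 19 2-ketone (6α-anisate; 4β-OH; C8=C9)
Conditions: Dess–Martin periodinane, CH2Cl2, 0 °C → rt
Reagents that add atoms: none
Why: Dess–Martin oxidation acts on the only secondary alcohol under near-neutral conditions that should not dehydrate or retro-aldolise the resulting β-hydroxy ketone.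

Step 16
Reactants: 19 2-ketone
Product: 20 2α-alcohol (6α-anisate; 4β-OH; C8=C9)
Conditions: Me4NBH(OAc)3, MeCN–AcOH, −20 °C → rt
Reagents that add atoms: none
Why: Evans–Saksena reduction, in which the pseudoaxial 4β-hydroxyl replaces an acetate on boron and hydride is passed intramolecularly to the β face of C2 to give the 2α-alcohol (trans-1,3-diol), the opposite of what an external hydride avoiding the C1 methyl would give, while the ester and the alkene are inert to this reagent.

Step 17
Reactants: 20 2α-alcohol
Product: 21 2α-acetate (6α-anisate; 4β-OH; C8=C9)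
Conditions: Ac2O, DMAP (cat.), pyridine, rt
Reagents that add atoms: acetic anhydride CC(=O)OC(C)=O
Why: DMAP-catalysed acetylation reacts at the only secondary hydroxyl and leaves the hindered tertiary 4β-hydroxyl free.

Step 18
Reactants: 21 2α-acetate
Product: 22 target CNP0317703.1
Conditions: dimethyldioxirane (acetone solution), CH2Cl2, −20 → 0 °C
Reagents that add atoms: dimethyldioxirane CC1(C)OO1
Why: Concerted dioxirane epoxidation under neutral conditions should deliver oxygen to the open α face of C8=C9, because in the chair cycloheptene of the trans-fused skeleton the axial C1 methyl and H6 cover the β face, and the absence of acid protects the trisubstituted epoxide from transannular opening by the 4β-hydroxyl.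

**Compound list**

1 | (S)-4-(tert-butyldimethylsilyloxy)cyclopent-2-en-1-one | O=C1C=C[C@@H](O[Si](C)(C)C(C)(C)C)C1 | starting material
2 | (3S,4S)-4-(tert-butyldimethylsilyloxy)-3-methyl-1-(trimethylsilyloxy)cyclopent-1-ene | C[Si](C)(C)OC1=C[C@H](C)[C@@H](O[Si](C)(C)C(C)(C)C)C1 | intermediate
3 | (S)-4-(tert-butyldimethylsilyloxy)-3-methylcyclopent-2-en-1-one | O=C1C=C(C)[C@@H](O[Si](C)(C)C(C)(C)C)C1 | intermediate
4 | (S)-4-(tert-butyldimethylsilyloxy)-2-iodo-3-methylcyclopent-2-en-1-one | O=C1C(I)=C(C)[C@@H](O[Si](C)(C)C(C)(C)C)C1 | intermediate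
5 | (R)-(−)-linalool, (3R)-3,7-dimethylocta-1,6-dien-3-ol | C=C[C@](C)(O)CCC=C(C)C | starting material
6 | (3R)-3,7-dimethyl-3-(triethylsilyloxy)octa-1,6-diene | C=C[C@](C)(O[Si](CC)(CC)CC)CCC=C(C)C | intermediate
7 | (4R)-4-methyl-4-(triethylsilyloxy)hex-5-enal | C=C[C@](C)(O[Si](CC)(CC)CC)CCC=O | intermediate
8 | triisopropyl{[(1Z,4R)-4-methyl-4-(triethylsilyloxy)hexa-1,5-dien-1-yl]oxy}silane (Z drawn; geometry irrelevant) | C=C[C@](C)(O[Si](CC)(CC)CC)C/C=C\O[Si](C(C)C)(C(C)C)C(C)C | intermediate
9 | (3R)-3-methyl-3-(triethylsilyloxy)pent-4-enal | C=C[C@](C)(O[Si](CC)(CC)CC)CC=O | intermediate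
10 | coupling product, 2S,6R,8R allylic alcohol | C=C[C@](C)(O[Si](CC)(CC)CC)C[C@@H](O)C1=C(C)[C@@H](O[Si](C)(C)C(C)(C)C)CC1=O | intermediate
11 | photoprecursor, 2S-OTBS, 6R-OTES, 8R-OTES enone | C=C[C@](C)(O[Si](CC)(CC)CC)C[C@@H](O[Si](CC)(CC)CC)C1=C(C)[C@@H](O[Si](C)(C)C(C)(C)C)CC1=O | intermediate
12 | tricyclic cyclobutane photoadduct | CC[Si](CC)(CC)O[C@@H]2C[C@@](C)(O[Si](CC)(CC)CC)[C@H]4C[C@]3(C)[C@@H](O[Si](C)(C)C(C)(C)C)CC(=O)[C@@]234 | intermediate
13 | samarium enolate (C4–O–SmI2, C4=C5, C8=C9) | CC[Si](CC)(CC)O[C@@H]2CC(C)=CC[C@]3(C)[C@@H](O[Si](C)(C)C(C)(C)C)CC(O[Sm](I)I)=C23 | intermediate (not isolated)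
14 | trans-fused C4 ketone, 5α-H, 2β-OTBS, 6α-OTES, C8=C9 | CC[Si](CC)(CC)O[C@@H]2CC(C)=CC[C@]3(C)[C@@H](O[Si](C)(C)C(C)(C)C)CC(=O)[C@@H]23 | intermediate
15 | 4β-hydroxy-4α-isopropyl compound, 6α-OTES, 2β-OTBS | CC[Si](CC)(CC)O[C@@H]2CC(C)=CC[C@]3(C)[C@@H](O[Si](C)(C)C(C)(C)C)C[C@](O)(C(C)C)[C@@H]23 | intermediate (not isolated)
16 | 4β,6α-diol, 2β-OTBS | O[C@@H]2CC(C)=CC[C@]3(C)[C@@H](O[Si](C)(C)C(C)(C)C)C[C@](O)(C(C)C)[C@@H]23 | intermediate
17 | 6α-(4-methoxybenzoate), 2β-OTBS | COc1ccc(C(=O)O[C@@H]2CC(C)=CC[C@]3(C)[C@@H](O[Si](C)(C)C(C)(C)C)C[C@](O)(C(C)C)[C@@H]23)cc1 | intermediate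
18 | 2β-alcohol | COc1ccc(C(=O)O[C@@H]2CC(C)=CC[C@]3(C)[C@@H](O)C[C@](O)(C(C)C)[C@@H]23)cc1 | intermediate
19 | 2-ketone | COc1ccc(C(=O)O[C@@H]2CC(C)=CC[C@]3(C)C(=O)C[C@](O)(C(C)C)[C@@H]23)cc1 | intermediate
20 | 2α-alcohol | COc1ccc(C(=O)O[C@@H]2CC(C)=CC[C@]3(C)[C@H](O)C[C@](O)(C(C)C)[C@@H]23)cc1 | intermediate
21 | 2α-acetate, C8=C9 | COc1ccc(C(=O)O[C@@H]2CC(C)=CC[C@]3(C)[C@H](OC(C)=O)C[C@](O)(C(C)C)[C@@H]23)cc1 | intermediate
22 | CNP0317703.1: 2α-acetoxy-8α,9α-epoxy-4β-hydroxy-4α-isopropyl-6α-(4-methoxybenzoyloxy) trans-fused bicycle | COc1ccc(C(=O)O[C@@H]2C[C@]3(C)O[C@@H]3C[C@]3(C)[C@H](OC(C)=O)C[C@](O)(C(C)C)[C@@H]23)cc1 | target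

Total step count: 18.
Longest linear sequence: 15 steps (5 → 22, steps 4–18).

**Steps most likely to fail**

**Step 10.** Reversion of the 1,4-biradical, crossed closure or attack on the β face of the enone would erode the photocycloaddition. The fallback replaces photochemistry by ring-closing metathesis. It sets out from 3 and comes back at 14.
- Dess–Martin oxidation of commercial 3-methylbut-3-en-1-ol gives 3-methylbut-3-enal F1.
- Copper-mediated conjugate allylation of 3 (allylMgBr, CuBr·SMe2, TMSCl, THF, −78 °C) anti to the silyloxy group gives the allylated silyl enol ether F2.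
- The lithium enolate of F2 (MeLi) adds to F1 through a chair transition state to give the 5,6-anti aldol F3. Isomers at C5 and C6 would have to be separated.
- Silylation with TESOTf gives the diene TES ether F4.
- The second-generation Grubbs catalyst (CH2Cl2, reflux) closes C8=C9 to give 14.

**Step 11.** Protonation of the samarium enolate from the β face would spoil the tandem process, as would hydrogen abstraction by the C9 radical before its reduction. The fallback replaces kinetic by thermodynamic control at C5. It sets out from 12 and comes back at 14.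
- The same cleavage is run without regard to C5.
- The cis-fused 5β-H ketone F5 is separated and equilibrated under the weakly basic buffered conditions used to epimerise β-oxygenated cyclopentanones (KOAc, EtOH, rt), with recycling of recovered F5.
- Stronger bases are excluded because O2 and O6 are both β to the carbonyl.

**Step 8.** Insufficient or inverted catalyst control over the aldehyde face would give material of the wrong configuration at C6. That material is mismatched in step 10. The fallback replaces catalyst control by separation and inversion. It sets out from 4 and 9 and comes back at 10.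
- The ligand-free CrCl2/NiCl2 coupling gives 10 together with the 6S allylic alcohol F6, and the two diastereomers are separated by chromatography.
- A Mitsunobu reaction (4-nitrobenzoic acid, PPh3, DIAD, THF) inverts F6 to the 6R 4-nitrobenzoate F7.
- Mild methanolysis (K2CO3, MeOH, 0 °C) returns 10.

Further compounds
F1 | step 10 | 3-methylbut-3-enal | CC(=C)CC=O
F2 | step 10 | 3α-allyl-3β-methyl-4β-(tert-butyldimethylsilyloxy)-1-(trimethylsilyloxy)cyclopent-1-ene (allyl = C10, C9) | C[Si](C)(C)OC1=C[C@](C)(CC=C)[C@@H](O[Si](C)(C)C(C)(C)C)C1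
F3 | step 10 | 5,6-anti aldol (6α-OH, 5α-H, 1α-allyl, 2β-OTBS, methallyl on C6) | O[C@H](CC(C)=C)[C@@H]1C(=O)C[C@H](O[Si](C)(C)C(C)(C)C)[C@@]1(C)CC=C
F4 | step 10 | TES ether of F3 | CC[Si](CC)(CC)O[C@H](CC(C)=C)[C@@H]1C(=O)C[C@H](O[Si](C)(C)C(C)(C)C)[C@@]1(C)CC=C
F5 | step 11 | cis-fused 5β-H epimer of 14 | CC[Si](CC)(CC)O[C@@H]2CC(C)=CC[C@]3(C)[C@@H](O[Si](C)(C)C(C)(C)C)CC(=O)[C@H]23
F6 | step 8 | 6S epimer of 10 | C=C[C@](C)(O[Si](CC)(CC)CC)C[C@H](O)C1=C(C)[C@@H](O[Si](C)(C)C(C)(C)C)CC1=O
F7 | step 8 | 6R 4-nitrobenzoate of 10 | C=C[C@](C)(O[Si](CC)(CC)CC)C[C@@H](OC(=O)c2ccc(cc2)[N+](=O)[O-])C1=C(C)[C@@H](O[Si](C)(C)C(C)(C)C)CC1=O
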